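## Retrosynthetic overview

1. Target ⇐ global O-demethylation of its hexamethyl ether; the 1,4-dioxin (last ring formed) ⇐ quinone reduction, then intramolecular aryl bromide/phenol C–O closure.
2. The open precursor ⇐ a dibromo(methoxy)benzoquinone (future ring B) + 3,5-dimethoxyphenol (ring A, displaces the bromide para to OMe) + a bromodibenzofuranol (rings C/D, displaces the second bromide).
3. The dibenzofuran (furan = first ring formed) ⇐ a bromo(methoxy)benzoquinone + D3h-symmetric 1,3,5-trimethoxybenzene: conjugate arylation, then ipso-cyclisation with loss of MeOH.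
4. Both quinones ⇐ 2-bromo-6-methoxy-1,4-benzoquinone ⇐ oxidative dearomatisation of 2-bromo-6-methoxyphenol; this one dearomatised unit becomes rings B and C.
5. Ring order: furan (step 2), then dioxin (step 5). Rings: A = 3,5-dihydroxyphenoxy ring, B = dioxin ring carrying A, C = ring shared by dioxin and furan, D = outer furan-fused ring.

Assumption: the target (fucofuroeckol A skeleton, C24H14O11) has no stereocentre and no stable stereogenic axis; it is achiral, so no stereocontrol is needed.

## Route

Step 1
Reactants: 1 2-bromo-6-methoxyphenol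
Product: 2 2-bromo-6-methoxy-1,4-benzoquinone
Conditions: Fremy's salt (2.2 equiv), aq. KH2PO4, acetone, 0 °C → rt
Reagents that add atoms: potassium nitrosodisulfonate (Fremy's salt), [K+].[K+].[O]N(S(=O)(=O)[O-])S(=O)(=O)[O-]
Why: Teuber oxidation: Fremy's radical converts a 2,6-disubstituted phenol with a free para position into the p-quinone, dearomatising the ring and installing the C-4 oxygen (no stereocentre is formed here or anywhere in the route).

Step 2
Reactants: 2 2-bromo-6-methoxy-1,4-benzoquinone; 3 1,3,5-trimethoxybenzene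
Product: 5 1-bromo-3,7,9-trimethoxydibenzo[b,d]furan-2-ol, via arylhydroquinone 4 (not isolated)
Conditions: 3 (2.5 equiv), TfOH (0.2 equiv), HFIP, 0 °C, 2 added slowly; then TfOH (1.0 equiv), 55 °C
Reagents that add atoms: none
Why: Proposed new method: acid-catalysed Friedel–Crafts-type conjugate arylation of the quinone (known) puts the arene at C-3, the only CH that is β to the non-vinylogous carbonyl, next to C–Br and para to C–OMe; the hydroquinone OH flanking the new biaryl bond of 4 then attacks an ortho C–OMe of the C-protonated trimethoxyphenyl ring and expels MeOH (five-ring ipso-substitution via the arenium ion; closest known reactions are the acid cyclodehydration of 2-(2,4,6-trihydroxyphenyl)hydroquinones to dibenzofurans and acid-catalysed alkoxy exchange of phloroglucinol ethers), and the symmetry of 3 excludes any regioisomer.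

Step 3
Reactants: 2 2-bromo-6-methoxy-1,4-benzoquinone
Product: 7 2,3-dibromo-5-methoxy-1,4-benzoquinone, via dibromohydroquinone 6 (not isolated)
Conditions: HBr (33% in AcOH, 1.1 equiv), CHCl3, 0 °C → rt; then aq. FeCl3 (2.5 equiv), rt
Reagents that add atoms: hydrogen bromide, Br
Why: Conjugate hydrobromination of a quinone followed by reoxidation: bromide adds at C-3, directed both by the adjacent bromine and by the para methoxy group (as in HCl + chlorobenzoquinone → 2,3-dichlorohydroquinone), and Fe(III), which cannot oxidise bromide, returns the quinone.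

Step 4
Reactants: 7 2,3-dibromo-5-methoxy-1,4-benzoquinone; 8 3,5-dimethoxyphenol; 5 1-bromo-3,7,9-trimethoxydibenzo[b,d]furan-2-ol
Product: 10 3-[(1-bromo-3,7,9-trimethoxydibenzo[b,d]furan-2-yl)oxy]-2-(3,5-dimethoxyphenoxy)-5-methoxy-1,4-benzoquinone, via monoaryloxy bromoquinone 9 (not isolated)
Conditions: 8 (1.0 equiv), Cs2CO3 (1.1 equiv), MeCN, −20 → 0 °C; then 5 (1.05 equiv), Cs2CO3 (1.2 equiv), 50 °C
Reagents that add atoms: none
Why: Sequential addition–elimination of aryloxides on a haloquinone: the methoxy group turns C-1=O into a vinylogous ester, so the first phenoxide adds β to C-4=O and displaces the bromide para to C–OMe (C-2), and the less reactive C-3 bromide is then displaced by the hindered dibenzofuranolate on warming, as in the known conversion of 2,5-diaryloxy-3,6-dihaloquinones into tetra-aryloxyquinones.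

Step 5
Reactants: 10 3-[(1-bromo-3,7,9-trimethoxydibenzo[b,d]furan-2-yl)oxy]-2-(3,5-dimethoxyphenoxy)-5-methoxy-1,4-benzoquinone
Product: 12 fucofuroeckol A hexamethyl ether (only the ring-B OH ortho to the 3,5-dimethoxyphenoxy group is free), via bromohydroquinone 11 (not isolated)
Conditions: Na2S2O4, THF/H2O, rt; crude 11 under Ar: CuI (20 mol%), N,N-dimethylglycine (40 mol%), Cs2CO3 (3 equiv), dioxane, 100 °C
Reagents that add atoms: none
Why: Dithionite reduces the quinone to hydroquinone 11, whose OH ortho to the dibenzofuranyloxy group closes the six-membered dioxin by intramolecular Ullmann C–O coupling with the neighbouring aryl bromide (classical o-halophenoxyphenol → dibenzodioxin closure), the other OH having no halide within reach.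

Step 6
Reactants: 12 fucofuroeckol A hexamethyl ether
Product: 13 fucofuroeckol A (target)
Conditions: BBr3 (15 equiv), CH2Cl2, −78 °C → rt; then H2O, 0 °C, under Ar
Reagents that add atoms: none
Why: Lewis acid-mediated demethylation: BBr3 cleaves all six aryl methyl ethers while the diaryl ether, dioxin and furan C–O bonds are inert, giving the achiral heptaphenol.

## Compound list

1 | 2-bromo-6-methoxyphenol | COc1cccc(Br)c1O | starting material
2 | 2-bromo-6-methoxy-1,4-benzoquinone | COC1=CC(=O)C=C(Br)C1=O | intermediate
3 | 1,3,5-trimethoxybenzene | COc1cc(OC)cc(OC)c1 | starting material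
4 | 2-bromo-6-methoxy-3-(2,4,6-trimethoxyphenyl)benzene-1,4-diol | COc1cc(O)c(-c2c(OC)cc(OC)cc2OC)c(Br)c1O | intermediate
5 | 1-bromo-3,7,9-trimethoxydibenzo[b,d]furan-2-ol | COc1cc2oc3cc(OC)cc(OC)c3c2c(Br)c1O | intermediate
6 | 2,3-dibromo-5-methoxybenzene-1,4-diol | COc1cc(O)c(Br)c(Br)c1O | intermediate
7 | 2,3-dibromo-5-methoxy-1,4-benzoquinone | COC1=CC(=O)C(Br)=C(Br)C1=O | intermediate
8 | 3,5-dimethoxyphenol | COc1cc(O)cc(OC)c1 | starting material
9 | 3-bromo-2-(3,5-dimethoxyphenoxy)-5-methoxy-1,4-benzoquinone | COC1=CC(=O)C(Oc2cc(OC)cc(OC)c2)=C(Br)C1=O | intermediate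
10 | 3-[(1-bromo-3,7,9-trimethoxydibenzo[b,d]furan-2-yl)oxy]-2-(3,5-dimethoxyphenoxy)-5-methoxy-1,4-benzoquinone | COC1=CC(=O)C(Oc2cc(OC)cc(OC)c2)=C(Oc2c(OC)cc3oc4cc(OC)cc(OC)c4c3c2Br)C1=O | intermediate
11 | 3-[(1-bromo-3,7,9-trimethoxydibenzo[b,d]furan-2-yl)oxy]-2-(3,5-dimethoxyphenoxy)-5-methoxybenzene-1,4-diol | COc1cc(O)c(Oc2cc(OC)cc(OC)c2)c(Oc2c(OC)cc3oc4cc(OC)cc(OC)c4c3c2Br)c1O | intermediate
12 | fucofuroeckol A hexamethyl ether (ring-A, ring-D, ring-C oxygens and the ring-B oxygen para to the aryloxy group as OMe; ring-B OH ortho to the aryloxy group free) | COc1cc(OC)cc(Oc2c(O)cc(OC)c3c2Oc2c(OC)cc4oc5cc(OC)cc(OC)c5c4c2O3)c1 | intermediate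
13 | fucofuroeckol A: 3,5-dihydroxyphenoxy-substituted benzofuro-fused dibenzo[b,e][1,4]dioxin heptaol (CNP0256302.0) | Oc1cc(O)cc(Oc2c(O)cc(O)c3c2Oc2c(O)cc4oc5cc(O)cc(O)c5c4c2O3)c1 | target

## Step count and risks

Total steps: 6. Longest linear sequence: 5 (steps 1, 2, 4, 5, 6 or 1, 3, 4, 5, 6).

**Step 2** is the most likely to fail. The arylation is precedented, but the ring closure with loss of MeOH is unproven and may stop at 4 or give the arylquinone by redox exchange with 2. The fallback sets out from 2 and returns at 5. Quinone 2 is condensed with 3,5-dimethoxyphenol 8 under mild Brønsted acid hydrogen-bond catalysis (diphenyl phosphate, toluene, rt), the free OH of 8 directing C-arylation ortho to itself. This gives 2-bromo-3-(2-hydroxy-4,6-dimethoxyphenyl)-6-methoxybenzene-1,4-diol F1, which is isolated. F1 is closed by classical acid cyclodehydration of the 2,2'-dihydroxybiaryl (TsOH, toluene, reflux, loss of water from the phloroglucinol-type ring) to 5.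

**Step 4** is risky in its second displacement. The dibenzofuranolate is di-ortho-substituted and the remaining C–Br sits on a doubly donor-substituted quinone, so the reaction may be slow or may exchange the aryloxy or methoxy groups. The fallback sets out from 9 (made from 7 and 8 alone and isolated) and from 5, and returns at 12. It replaces the quinone displacement by a copper-mediated head-to-tail condensation of two ortho-bromophenols.
- 9 is reduced (Na2S2O4) to 3-bromo-2-(3,5-dimethoxyphenoxy)-5-methoxybenzene-1,4-diol F2.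
- The less hindered OH of F2 is silylated (TIPSCl, imidazole) to 2-bromo-3-(3,5-dimethoxyphenoxy)-6-methoxy-4-[(triisopropylsilyl)oxy]phenol F3.
- F3 and 5 are coupled (CuI, picolinic acid, K3PO4, toluene, 110 °C). Each phenoxide displaces the other partner's bromide, the second C–O bond forming intramolecularly, to give the O-triisopropylsilyl ether of 12 F4. Homodimers have to be separated.
- TBAF converts F4 into 12.

**Step 5** is risky because the free hydroquinone 11 can be reoxidised to 10 under the copper conditions and the bromide lies in the hindered bay position. The fallback sets out from 10 and returns at 12. It masks the hydroquinone so that it can no longer revert to the quinone, and uses palladium for the closure.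
- After dithionite reduction, the less hindered OH is silylated (TBSCl, imidazole) to the mono-tert-butyldimethylsilyl ether of 11 F5, an air-stable monophenol.
- F5 is cyclised by Pd-catalysed intramolecular C–O coupling (Pd(OAc)2, t-BuXPhos, K3PO4, toluene, 100 °C) to the O-tert-butyldimethylsilyl ether of 12 F6.
- TBAF converts F6 into 12.

## Further compounds

F1 | step 2 | 2-bromo-3-(2-hydroxy-4,6-dimethoxyphenyl)-6-methoxybenzene-1,4-diol | COc1cc(O)c(-c2c(O)cc(OC)cc2OC)c(Br)c1O
F2 | step 4 | 3-bromo-2-(3,5-dimethoxyphenoxy)-5-methoxybenzene-1,4-diol | COc1cc(O)c(Oc2cc(OC)cc(OC)c2)c(Br)c1O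
F3 | step 4 | 2-bromo-3-(3,5-dimethoxyphenoxy)-6-methoxy-4-[(triisopropylsilyl)oxy]phenol | COc1cc(O[Si](C(C)C)(C(C)C)C(C)C)c(Oc2cc(OC)cc(OC)c2)c(Br)c1O
F4 | step 4 | O-triisopropylsilyl ether of 12 | COc1cc(OC)cc(Oc2c(O[Si](C(C)C)(C(C)C)C(C)C)cc(OC)c3c2Oc2c(OC)cc4oc5cc(OC)cc(OC)c5c4c2O3)c1
F5 | step 5 | mono-tert-butyldimethylsilyl ether of 11 (silyl on the OH next to the 3,5-dimethoxyphenoxy group) | COc1cc(O[Si](C)(C)C(C)(C)C)c(Oc2cc(OC)cc(OC)c2)c(Oc2c(OC)cc3oc4cc(OC)cc(OC)c4c3c2Br)c1O
F6 | step 5 | O-tert-butyldimethylsilyl ether of 12 | COc1cc(OC)cc(Oc2c(O[Si](C)(C)C(C)(C)C)cc(OC)c3c2Oc2c(OC)cc4oc5cc(OC)cc(OC)c5c4c2O3)c1
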